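**Retrosynthetic overview**
1. Locants used below: C-1 to C-9 are the nine-carbon bridge (C-1 on bridgehead C-14, C-9 on bridgehead C-10); the six-membered ring is C-10, C-11 (spiro-epoxide carbon), C-12, C-13, C-14, C-15 (quaternary, CO2H); C-16 to C-19 are the 4-methylpent-3-enyl chain. Both bridge alkenes (C-2=C-3, C-6=C-7) are Z.
2. End game: the oxirane is closed last from a tertiary alkoxide and a primary tosylate; CO2H comes from a neopentyl CH2OSi group; the side chain comes from CHO (Wittig, then B-alkyl Suzuki); the C-11 oxygen comes from Sharpless epoxidation and hydride opening of a C-11=C-12 allylic alcohol.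
3. Key disconnection: in the six-membered ring the bonds C-13–C-14 and C-10–C-15 lie para to each other, and C-11 (next to C-10) carries the exocyclic CH2O. With a C-11=C-12 double bond the ring is therefore a Diels–Alder retron. Because the nine-carbon bridge joins the diene terminus C-10 to the dienophile carbon C-14, cutting both bonds opens the six- and the twelve-membered ring together and gives an acyclic, achiral tetraenal. Its enal carbon C-15 carries CHO (activating group, future side chain) and CH2OSi (future CO2H).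
4. Precursor: three small pieces joined by two B-alkyl Suzuki couplings (C-5–C-6 and C-9–C-10). The Z alkenes and the diene come from copper-catalysed carbomagnesiation/iodination of propargyl alcohol and from (Z)-3-methylpent-2-en-4-yn-1-ol. The enal end comes from ylide homologation, Wittig reaction with a dihydroxyacetone ketal and site-selective oxidation.
5. Ring order: six- and twelve-membered carbocycles together in step 15; oxirane in step 24.

Key step: step 15

Assumption: by the usual model for 2-substituted acroleins the (R)-configured oxazaborolidinium ion is taken to expose the Re face of the enal α-carbon C-15, which leads to 23; should the sense prove opposite, the (S) antipode of the catalyst is the one to use.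

**Route**

Step 1
Reactants: 1 prop-2-yn-1-ol
Product: 3 (2Z)-3-iodo-2-methylprop-2-en-1-ol, via chelated alkenylmagnesium alkoxide 2 (not isolated)
Conditions: MeMgBr (2.3 equiv), CuI (10 mol %), THF, 0 °C → rt; then I2, −20 °C
Reagents that add atoms: methylmagnesium bromide, C[Mg]Br; iodine, II
Why: Copper-catalysed anti-carbomagnesiation of the propargylic alkoxide puts Me on the internal carbon and Mg on the terminal carbon inside a five-membered O–Mg chelate, so iodinolysis with retention should give the iodide cis to CH2OH (Z).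

Step 2
Reactants: 3 (2Z)-3-iodo-2-methylprop-2-en-1-ol
Product: 4 (2Z)-3-iodo-2-methylprop-2-enal
Conditions: MnO2 (activated, excess), CH2Cl2, rt, dark
Reagents that add atoms: none
Why: MnO2 oxidation of the primary allylic alcohol is neutral and heterogeneous and should leave the Z β-iodo enal geometry intact.

Step 3
Reactants: 4 (2Z)-3-iodo-2-methylprop-2-enal
Product: 5 (1Z)-1-iodo-2-methylbuta-1,3-diene
Conditions: Ph3PCH3Br, KN(SiMe3)2, THF, −78 → 0 °C; product kept as a pentane solution
Reagents that add atoms: methyltriphenylphosphonium bromide, C[P+](c1ccccc1)(c1ccccc1)c1ccccc1.[Br-]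
Why: Wittig methylenation of the aldehyde with the non-stabilised ylide builds the vinyl group without touching the vinyl iodide or its geometry.

Step 4
Reactants: 1 prop-2-yn-1-ol
Product: 7 (2Z)-2-(iodomethylidene)but-3-en-1-ol, via chelated dienylmagnesium alkoxide 6 (not isolated)
Conditions: vinylmagnesium bromide (2.5 equiv), CuI (10 mol %), THF, 0 °C → rt; then I2, −20 °C
Reagents that add atoms: vinylmagnesium bromide, C=C[Mg]Br; iodine, II
Why: The same copper-catalysed anti-carbomagnesiation/iodinolysis puts iodine cis to CH2OH and trans to the new vinyl group, which is the diene geometry that later holds the tether in the outside position.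

Step 5
Reactants: 7 (2Z)-2-(iodomethylidene)but-3-en-1-ol
Product: 8 tert-butyl{[(2Z)-2-(iodomethylidene)but-3-en-1-yl]oxy}dimethylsilane
Conditions: TBSCl, imidazole, CH2Cl2, 0 °C
Reagents that add atoms: tert-butyldimethylsilyl chloride, CC(C)(C)[Si](C)(C)Cl
Why: Standard silylation of the primary allylic alcohol; the ether has to survive two Suzuki couplings and the Lewis acid of step 15.

Step 6
Reactants: 9 (2Z)-3-methylpent-2-en-4-yn-1-ol
Product: 10 (2Z)-3-methylpenta-2,4-dien-1-ol
Conditions: H2 (1 atm), Pd/CaCO3 poisoned with Pb(OAc)2 (Lindlar catalyst), quinoline, EtOAc, 0 °C, stopped after one equivalent of H2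
Reagents that add atoms: none
Why: Lindlar semi-hydrogenation of the terminal alkyne of the conjugated enyne should stop at the diene and leave the trisubstituted Z alkene unchanged.

Step 7
Reactants: 10 (2Z)-3-methylpenta-2,4-dien-1-ol; 5 (1Z)-1-iodo-2-methylbuta-1,3-diene
Product: 12 (2Z,6Z)-3,7-dimethylnona-2,6,8-trien-1-ol, via bis(9-BBN) adduct 11 (not isolated)
Conditions: 9-BBN (2.05 equiv), THF, 0 °C → rt; then 5, PdCl2(dppf) (5 mol %), AsPh3, K3PO4 (aq), DMF, rt
Reagents that add atoms: none
Why: B-alkyl Suzuki–Miyaura coupling: 9-BBN adds to the terminal CH2 of the only monosubstituted alkene, and the alkylborane couples with vinyl iodide 5 with retention, which joins C-5 to C-6 and fixes the second Z alkene.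

Step 8
Reactants: 12 (2Z,6Z)-3,7-dimethylnona-2,6,8-trien-1-ol
Product: 13 (2Z,6Z)-1-bromo-3,7-dimethylnona-2,6,8-triene
Conditions: CBr4, PPh3, CH2Cl2, −20 °C; used at once
Reagents that add atoms: carbon tetrabromide, BrC(Br)(Br)Br
Why: Appel bromination of the primary allylic alcohol at low temperature should proceed without allylic transposition and keep the Z geometry.

Step 9
Reactants: 13 (2Z,6Z)-1-bromo-3,7-dimethylnona-2,6,8-triene
Product: 14 [(3Z,7Z)-4,8-dimethyldeca-3,7,9-trien-1-yl]triphenylphosphonium bromide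
Conditions: Ph3PCH3Br, KN(SiMe3)2 (1.0 equiv), THF, −78 °C; then 13, −78 → 0 °C; salt precipitated with Et2O/pentane, filtered and dried
Reagents that add atoms: methyltriphenylphosphonium bromide, C[P+](c1ccccc1)(c1ccccc1)c1ccccc1.[Br-]
Why: SN2 alkylation of methylenetriphenylphosphorane at the primary allylic bromide gives the one-carbon-homologated phosphonium salt (the new carbon is C-14); one equivalent of ylide at low temperature and precipitation of the salt should limit proton transfer between product and unreacted ylide.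

Step 10
Reactants: 14 [(3Z,7Z)-4,8-dimethyldeca-3,7,9-trien-1-yl]triphenylphosphonium bromide; 15 2,2-dimethyl-1,3-dioxan-5-one
Product: 17 5-[(3Z,7Z)-4,8-dimethyldeca-3,7,9-trien-1-ylidene]-2,2-dimethyl-1,3-dioxane, via phosphonium ylide 16 (not isolated)
Conditions: KN(SiMe3)2 (1.0 equiv), THF, −78 °C; then 15, −78 °C → rt
Reagents that add atoms: none
Why: Deprotonation of the alkylphosphonium salt gives the non-stabilised ylide, and Wittig olefination with the symmetrical ketone forms C-14=C-15 without any E/Z question.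

Step 11
Reactants: 17 5-[(3Z,7Z)-4,8-dimethyldeca-3,7,9-trien-1-ylidene]-2,2-dimethyl-1,3-dioxane
Product: 18 2-[(3Z,7Z)-4,8-dimethyldeca-3,7,9-trien-1-ylidene]propane-1,3-diol
Conditions: AcOH/THF/H2O (3:1:1), rt
Reagents that add atoms: none
Why: Mild acid hydrolysis of the 1,3-dioxane ketal frees the 2-alkylidene-1,3-diol; the dienes tolerate aqueous acetic acid.

Step 12
Reactants: 18 2-[(3Z,7Z)-4,8-dimethyldeca-3,7,9-trien-1-ylidene]propane-1,3-diol; 8 tert-butyl{[(2Z)-2-(iodomethylidene)but-3-en-1-yl]oxy}dimethylsilane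
Product: 20 2-[(3Z,7Z,11Z)-12-({[tert-butyl(dimethyl)silyl]oxy}methyl)-4,8-dimethyltetradeca-3,7,11,13-tetraen-1-ylidene]propane-1,3-diol, via tris(9-BBN) adduct 19 (not isolated)
Conditions: 9-BBN (3.1 equiv), THF, 0 °C → rt; then 8, PdCl2(dppf) (5 mol %), AsPh3, K3PO4 (aq), DMF, rt
Reagents that add atoms: none
Why: Second B-alkyl Suzuki–Miyaura coupling: only the terminal vinyl group is hydroborated (the hydroxyls are masked as borinates, the trisubstituted alkenes are inert), and coupling with 8 with retention forms C-9–C-10 and the 2-(silyloxymethyl)-1,3-diene with the tether trans to the vinyl group.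

Step 13
Reactants: 20 the tetraene diol
Product: 21 (2E,5Z,9Z,13Z)-14-({[tert-butyl(dimethyl)silyl]oxy}methyl)-2-(hydroxymethyl)-6,10-dimethylhexadeca-2,5,9,13,15-pentaenal
Conditions: MnO2 (activated, added in portions), CH2Cl2, 0 °C, stopped at the mono-aldehyde
Reagents that add atoms: none
Why: MnO2 should oxidise the less hindered of the two allylic hydroxymethyl groups, the one cis to the vinylic hydrogen, which gives the conjugated E enal with CHO trans to C-1; the second hydroxymethyl is then cross-conjugated and more hindered and should react more slowly.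

Step 14
Reactants: 21 the hydroxy enal
Product: 22 (2E,5Z,9Z,13Z)-14-({[tert-butyl(dimethyl)silyl]oxy}methyl)-2-({[tert-butyl(diphenyl)silyl]oxy}methyl)-6,10-dimethylhexadeca-2,5,9,13,15-pentaenal
Conditions: TBDPSCl, imidazole, CH2Cl2, 0 °C
Reagents that add atoms: tert-butyldiphenylsilyl chloride, CC(C)(C)[Si](Cl)(c1ccccc1)c1ccccc1
Why: Silylation of the remaining primary alcohol gives a robust ether that can be told apart from the allylic TBS ether later.

Step 15
Reactants: 22 the acyclic tetraenal
Product: 23 bicyclo[9.3.1]pentadecatriene aldehyde (C-2=C-3 Z, C-6=C-7 Z, C-11=C-12; 15-CHO cis to C-9 and trans to C-1; 15-CH2OTBDPS; 11-CH2OTBS; 10-H and 14-H trans)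
Conditions: (R)-3,3-diphenyl-1-(o-tolyl)tetrahydro-1H,3H-pyrrolo[1,2-c][1,3,2]oxazaborole (40 mol %), Tf2NH (33 mol %), CH2Cl2, −78 °C; 22 added by syringe pump over 10 h (final 2 mM); then −40 °C
Reagents that add atoms: none
Why: Proposed new method: a chiral oxazaborolidinium ion binds the s-trans E enal, and the tethered 1,2-disubstituted butadiene adds through an asynchronous concerted [4+2] transition state (C-13–C-14 leading, C-10–C-15 lagging); the closest known reactions are oxazaborolidinium-catalysed Diels–Alder reactions of 2-substituted enals, their transannular variant and Lewis-acid-promoted macrocyclising intramolecular Diels–Alder reactions. The cyclohexene closes as the six-membered [4+2] ring and the twelve-membered carbocycle closes in the same event in the bridged mode, because the nine-carbon tether joins diene terminus C-10 to the β-carbon C-14 and so spans the one-carbon bridge C-15. C-14 and C-15 follow stereospecifically from the E enal (CHO trans to the tether) and C-10 from the diene geometry (tether outside); the endo-CHO transition state, which lets the tether leave on the open exo side, puts CHO cis to C-9 and trans to C-1, and the catalyst shields one enal face and so fixes the absolute configuration of all three centres. The step needs ortho regiochemistry (secured by the dominant 1-alkyl substituent of the diene, the β-polarised enal and the preference for a twelve- over an eleven-membered ring), endo selectivity, and ring closure over oligomerisation (slow addition, high dilution, a slight excess of oxazaborolidine over acid to suppress proton-initiated polyene cyclisation).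

Step 16
Reactants: 23 the adduct aldehyde
Product: 24 15-ethenyl analogue of 23 (CHO replaced by CH=CH2)
Conditions: Ph3PCH3Br, KN(SiMe3)2, THF, −78 → 0 °C
Reagents that add atoms: methyltriphenylphosphonium bromide, C[P+](c1ccccc1)(c1ccccc1)c1ccccc1.[Br-]
Why: Wittig methylenation of the non-enolisable neopentyl aldehyde; no stereocentre is touched.

Step 17
Reactants: 24 the vinyl compound; 25 1-bromo-2-methylprop-1-ene
Product: 27 15-(4-methylpent-3-en-1-yl) compound, via B-alkyl-9-BBN adduct 26 (not isolated)
Conditions: 9-BBN (1.5 equiv), THF, rt; then 25, PdCl2(dppf) (10 mol %), K3PO4 (aq), DMF, 50 °C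
Reagents that add atoms: none
Why: 9-BBN hydroborates only the monosubstituted vinyl group (the three trisubstituted alkenes are inert), and B-alkyl Suzuki–Miyaura coupling with 25 completes the side chain.

Step 18
Reactants: 27 the bis-silyl ether
Product: 28 allylic alcohol (11-CH2OH on C-11=C-12; 15-CH2OTBDPS kept)
Conditions: PPTS (cat.), MeOH/CH2Cl2, rt
Reagents that add atoms: none
Why: Acid-catalysed methanolysis removes the unhindered primary allylic TBS ether; the neopentyl TBDPS ether should survive.

Step 19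
Reactants: 28 the allylic alcohol
Product: 29 11,12-epoxy alcohol (oxirane oxygen cis to C-9 and trans to 15-CH2OTBDPS)
Conditions: Ti(OiPr)4 (20 mol %), L-(+)-diethyl tartrate (24 mol %), t-BuOOH (2 equiv), 4 Å molecular sieves, CH2Cl2, −20 °C
Reagents that add atoms: tert-butyl hydroperoxide, CC(C)(C)OO
Why: Sharpless asymmetric epoxidation: the titanium tartrate binds only the allylic alcohol, so the other alkenes are untouched, and L-(+)-tartrate should deliver oxygen to the face of C-11=C-12 on which C-9 lies (reagent control), which sets C-11.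

Step 20
Reactants: 29 the epoxy alcohol
Product: 30 1,2-diol (11-OH tertiary and cis to C-9; 11-CH2OH; C-12 now CH2)
Conditions: LiAlH4, THF, 0 °C → rt; aq. potassium sodium tartrate work-up
Reagents that add atoms: none
Why: Hydride opens the trisubstituted epoxide by SN2 attack at the less substituted carbon C-12, delivered anti to the C–O bond from the primary alkoxyaluminate, so the C-11–O bond and its configuration are kept.

Step 21
Reactants: 30 the diol
Product: 31 primary tosylate (11-CH2OTs; tertiary 11-OH free)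
Conditions: TsCl, pyridine, DMAP (cat.), 0 °C
Reagents that add atoms: p-toluenesulfonyl chloride, Cc1ccc(cc1)S(Cl)(=O)=O
Why: Selective sulfonylation of the primary hydroxyl; the tertiary hydroxyl does not react, and in pyridine the hydroxy tosylate should not yet cyclise.

Step 22
Reactants: 31 the tosylate
Product: 32 neopentyl alcohol (15-CH2OH)
Conditions: HF·pyridine, pyridine, THF, 0 °C → rt
Reagents that add atoms: none
Why: Buffered HF·pyridine cleaves the TBDPS ether under non-basic conditions, so the hydroxy tosylate is carried on unchanged.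

Step 23
Reactants: 32 the primary alcohol
Product: 33 aldehyde (15-CHO)
Conditions: Dess–Martin periodinane, NaHCO3, CH2Cl2, 0 °C → rt
Reagents that add atoms: none
Why: Dess–Martin oxidation of the neopentyl primary alcohol; the tertiary alcohol, the tosylate and the alkenes are inert.

Step 24
Reactants: 33 the aldehyde
Product: 35 CNP0116395.1 (10R,11S,14R,15S in the locants used here), via hydroxy tosylate acid 34 (not isolated)
Conditions: NaClO2, NaH2PO4, 2-methylbut-2-ene, t-BuOH/H2O, 0 °C; then NaOH (aq) to pH 13, rt; work-up cold at pH 5–6 (NaH2PO4)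
Reagents that add atoms: sodium chlorite, [Na+].[O-]Cl=O
Why: Pinnick oxidation gives the acid, and at pH 13 the tertiary alkoxide displaces the primary tosylate (3-exo-tet) to close the spiro-oxirane with retention at C-11, so the acid-sensitive epoxy acid appears only in the last operation.

**Compound list**
1 | prop-2-yn-1-ol | C#CCO | starting material
2 | 4-methyl-2,5-dihydro-1,2-oxamagnesole (chelated alkenylmagnesium alkoxide) | CC1=C[Mg]OC1 | intermediate
3 | (2Z)-3-iodo-2-methylprop-2-en-1-ol | OC/C(C)=C\I | intermediate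
4 | (2Z)-3-iodo-2-methylprop-2-enal | O=C/C(C)=C\I | intermediate
5 | (1Z)-1-iodo-2-methylbuta-1,3-diene | C=C/C(C)=C\I | intermediate
6 | 4-ethenyl-2,5-dihydro-1,2-oxamagnesole (chelated dienylmagnesium alkoxide) | C=CC1=C[Mg]OC1 | intermediate
7 | (2Z)-2-(iodomethylidene)but-3-en-1-ol | OC/C(C=C)=C\I | intermediate
8 | tert-butyl{[(2Z)-2-(iodomethylidene)but-3-en-1-yl]oxy}dimethylsilane | CC(C)(C)[Si](C)(C)OC/C(C=C)=C\I | intermediate
9 | (2Z)-3-methylpent-2-en-4-yn-1-ol | C#C/C(C)=C\CO | starting material
10 | (2Z)-3-methylpenta-2,4-dien-1-ol | C=C/C(C)=C\CO | intermediate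
11 | bis(9-BBN) adduct of 10 (C-5 borane, O-borinate) | C1CCC2CCCC1B2CC/C(C)=C\COB1C2CCCC1CCC2 | intermediate
12 | (2Z,6Z)-3,7-dimethylnona-2,6,8-trien-1-ol | C=C/C(C)=C\CC/C(C)=C\CO | intermediate
13 | (2Z,6Z)-1-bromo-3,7-dimethylnona-2,6,8-triene | C=C/C(C)=C\CC/C(C)=C\CBr | intermediate
14 | [(3Z,7Z)-4,8-dimethyldeca-3,7,9-trien-1-yl]triphenylphosphonium bromide | C=C/C(C)=C\CC/C(C)=C\CC[P+](c1ccccc1)(c1ccccc1)c1ccccc1.[Br-] | intermediate
15 | 2,2-dimethyl-1,3-dioxan-5-one | CC1(C)OCC(=O)CO1 | starting material
16 | [(3Z,7Z)-4,8-dimethyldeca-3,7,9-trien-1-ylidene]triphenylphosphorane | C=C/C(C)=C\CC/C(C)=C\CC=P(c1ccccc1)(c1ccccc1)c1ccccc1 | intermediate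
17 | 5-[(3Z,7Z)-4,8-dimethyldeca-3,7,9-trien-1-ylidene]-2,2-dimethyl-1,3-dioxane | C=C/C(C)=C\CC/C(C)=C\CC=C1COC(C)(C)OC1 | intermediate
18 | 2-[(3Z,7Z)-4,8-dimethyldeca-3,7,9-trien-1-ylidene]propane-1,3-diol | C=C/C(C)=C\CC/C(C)=C\CC=C(CO)CO | intermediate
19 | tris(9-BBN) adduct of 18 (C-9 borane, both hydroxyls as borinates) | C1CCC2CCCC1B2CC/C(C)=C\CC/C(C)=C\CC=C(COB1C2CCCC1CCC2)COB1C2CCCC1CCC2 | intermediate
20 | 2-[(3Z,7Z,11Z)-12-({[tert-butyl(dimethyl)silyl]oxy}methyl)-4,8-dimethyltetradeca-3,7,11,13-tetraen-1-ylidene]propane-1,3-diol | C=C/C(CO[Si](C)(C)C(C)(C)C)=C/CC/C(C)=C\CC/C(C)=C\CC=C(CO)CO | intermediate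
21 | (2E,5Z,9Z,13Z)-14-({[tert-butyl(dimethyl)silyl]oxy}methyl)-2-(hydroxymethyl)-6,10-dimethylhexadeca-2,5,9,13,15-pentaenal | C=C/C(CO[Si](C)(C)C(C)(C)C)=C/CC/C(C)=C\CC/C(C)=C\C/C=C(CO)/C=O | intermediate
22 | (2E,5Z,9Z,13Z)-14-({[tert-butyl(dimethyl)silyl]oxy}methyl)-2-({[tert-butyl(diphenyl)silyl]oxy}methyl)-6,10-dimethylhexadeca-2,5,9,13,15-pentaenal | C=C/C(CO[Si](C)(C)C(C)(C)C)=C/CC/C(C)=C\CC/C(C)=C\C/C=C(CO[Si](c1ccccc1)(c1ccccc1)C(C)(C)C)/C=O | intermediate
23 | Diels–Alder adduct: bicyclo[9.3.1]pentadecatriene with 15-CHO (cis to C-9, trans to C-1), 15-CH2OTBDPS, 11-CH2OTBS, C-11=C-12 | O=C[C@]1(CO[Si](c3ccccc3)(c3ccccc3)C(C)(C)C)[C@H]2C/C=C(/C)CC/C=C(/C)CC[C@H]1C(CO[Si](C)(C)C(C)(C)C)=CC2 | intermediate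
24 | 15-ethenyl analogue of 23 | C=C[C@]1(CO[Si](c3ccccc3)(c3ccccc3)C(C)(C)C)[C@H]2C/C=C(/C)CC/C=C(/C)CC[C@H]1C(CO[Si](C)(C)C(C)(C)C)=CC2 | intermediate
25 | 1-bromo-2-methylprop-1-ene | CC(C)=CBr | starting material
26 | B-alkyl-9-BBN adduct of 24 (boron on C-17) | C1CCC2CCCC1B2CC[C@]1(CO[Si](c3ccccc3)(c3ccccc3)C(C)(C)C)[C@H]2C/C=C(/C)CC/C=C(/C)CC[C@H]1C(CO[Si](C)(C)C(C)(C)C)=CC2 | intermediate
27 | 15-(4-methylpent-3-en-1-yl) bis-silyl ether | CC(C)=CCC[C@]1(CO[Si](c3ccccc3)(c3ccccc3)C(C)(C)C)[C@H]2C/C=C(/C)CC/C=C(/C)CC[C@H]1C(CO[Si](C)(C)C(C)(C)C)=CC2 | intermediate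
28 | allylic alcohol (11-CH2OH, C-11=C-12) | CC(C)=CCC[C@]1(CO[Si](c3ccccc3)(c3ccccc3)C(C)(C)C)[C@H]2C/C=C(/C)CC/C=C(/C)CC[C@H]1C(CO)=CC2 | intermediate
29 | 11,12-epoxy alcohol (oxygen cis to C-9) | CC(C)=CCC[C@]1(CO[Si](c3ccccc3)(c3ccccc3)C(C)(C)C)[C@H]2C/C=C(/C)CC/C=C(/C)CC[C@H]1[C@@]4(CO)O[C@H]4C2 | intermediate
30 | 11-hydroxy-11-(hydroxymethyl) diol (11-OH cis to C-9) | CC(C)=CCC[C@]1(CO[Si](c3ccccc3)(c3ccccc3)C(C)(C)C)[C@H]2C/C=C(/C)CC/C=C(/C)CC[C@H]1[C@](O)(CO)CC2 | intermediate
31 | primary tosylate of 30 | CC(C)=CCC[C@]1(CO[Si](c3ccccc3)(c3ccccc3)C(C)(C)C)[C@H]2C/C=C(/C)CC/C=C(/C)CC[C@H]1[C@](O)(COS(=O)(=O)c3ccc(C)cc3)CC2 | intermediate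
32 | 15-hydroxymethyl hydroxy tosylate | CC(C)=CCC[C@]1(CO)[C@H]2C/C=C(/C)CC/C=C(/C)CC[C@H]1[C@](O)(COS(=O)(=O)c3ccc(C)cc3)CC2 | intermediate
33 | 15-formyl hydroxy tosylate | CC(C)=CCC[C@]1(C=O)[C@H]2C/C=C(/C)CC/C=C(/C)CC[C@H]1[C@](O)(COS(=O)(=O)c3ccc(C)cc3)CC2 | intermediate
34 | 15-carboxy hydroxy tosylate | CC(C)=CCC[C@]1(C(=O)O)[C@H]2C/C=C(/C)CC/C=C(/C)CC[C@H]1[C@](O)(COS(=O)(=O)c3ccc(C)cc3)CC2 | intermediate
35 | CNP0116395.1 | CC(C)=CCC[C@]1(C(=O)O)[C@H]2C/C=C(/C)CC/C=C(/C)CC[C@H]1[C@@]1(CC2)CO1 | target

**Totals**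
Total steps: 24. Longest linear sequence: 21 steps (steps 1–3, then 7–24).

**Steps most likely to fail**

1. Step 15 (Proposed new method). What may go wrong: the cationic boron catalyst may turn over poorly at high dilution, may discriminate the enal faces poorly, or intermolecular cycloaddition may outrun ring closure. The fallback sets out from 22 and comes back at 29. Compound 22 would be cyclised without a chiral controller (Me2AlCl, CH2Cl2, −78 → −20 °C, 1 mM, or toluene with BHT at 80–110 °C), a Lewis-acid-promoted or thermal macrocyclising intramolecular Diels–Alder reaction. This should give racemic adduct, that is 23 together with its enantiomer, ent-adduct aldehyde F1. The racemate would be taken through steps 16–18 as written, so that 24, 26, 27 and 28 are accompanied by ent-vinyl compound F2, its 9-BBN adduct F3, ent-homoprenyl bis-silyl ether F4 and ent-allylic alcohol F5. Sharpless epoxidation with L-(+)-diethyl tartrate is reagent-controlled and should oxidise the same local face of the allylic alcohol in both enantiomers. Compound 28 should then give 29, while F5 should give the diastereomeric epoxy alcohol F6 (oxygen trans to C-9 and cis to CH2OTBDPS). The two are diastereomers and should separate on silica; 29 continues with step 20, and the absolute configuration is then set at the epoxidation instead of the cycloaddition.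

2. Step 13. What may go wrong: the two allylic hydroxymethyl groups may be discriminated poorly, or oxidation may run on to the dialdehyde. The fallback sets out from 20 and comes back at 22. Lipase-catalysed transesterification (Pseudomonas cepacia lipase, vinyl acetate, THF, rt) should acylate the less hindered hydroxymethyl and give the (E)-monoacetate F7. Silylation of the remaining hydroxyl (TBDPSCl, imidazole) would give acetate silyl ether F8, and methanolysis (K2CO3, MeOH) the allylic alcohol silyl ether F9. MnO2 oxidation of F9, which has only one free hydroxyl, gives 22 directly without passing through 21.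

3. Step 10. What may go wrong: the enolisable ketone 15 may transfer a proton to the basic ylide, so that enolisation replaces olefination and the yield collapses. The fallback sets out from 14 and comes back at 18. Ylide 16, generated from 14 with KN(SiMe3)2 as in step 10, would be trapped with the non-enolisable, strongly electrophilic diethyl oxomalonate (THF, −78 °C → rt) to give diethyl alkylidenemalonate F10. Reduction of both ester groups by 1,2-addition (AlH3 from LiAlH4/AlCl3, Et2O, −20 °C, or DIBAL-H, toluene, −78 °C) would then give diol 18 directly, without 17 and without the hydrolysis of step 11.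

**Further compounds**
F1 | step 15 | ent-adduct aldehyde (enantiomer of 23) | O=C[C@@]1(CO[Si](c3ccccc3)(c3ccccc3)C(C)(C)C)[C@@H]2C/C=C(/C)CC/C=C(/C)CC[C@@H]1C(CO[Si](C)(C)C(C)(C)C)=CC2
F2 | step 15 | ent-vinyl compound (enantiomer of 24) | C=C[C@@]1(CO[Si](c3ccccc3)(c3ccccc3)C(C)(C)C)[C@@H]2C/C=C(/C)CC/C=C(/C)CC[C@@H]1C(CO[Si](C)(C)C(C)(C)C)=CC2
F3 | step 15 | 9-BBN adduct of F2 (enantiomer of 26) | C1CCC2CCCC1B2CC[C@@]1(CO[Si](c3ccccc3)(c3ccccc3)C(C)(C)C)[C@@H]2C/C=C(/C)CC/C=C(/C)CC[C@@H]1C(CO[Si](C)(C)C(C)(C)C)=CC2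
F4 | step 15 | ent-homoprenyl bis-silyl ether (enantiomer of 27) | CC(C)=CCC[C@@]1(CO[Si](c3ccccc3)(c3ccccc3)C(C)(C)C)[C@@H]2C/C=C(/C)CC/C=C(/C)CC[C@@H]1C(CO[Si](C)(C)C(C)(C)C)=CC2
F5 | step 15 | ent-allylic alcohol (enantiomer of 28) | CC(C)=CCC[C@@]1(CO[Si](c3ccccc3)(c3ccccc3)C(C)(C)C)[C@@H]2C/C=C(/C)CC/C=C(/C)CC[C@@H]1C(CO)=CC2
F6 | step 15 | diastereomeric epoxy alcohol from F5 (oxygen trans to C-9) | CC(C)=CCC[C@@]1(CO[Si](c3ccccc3)(c3ccccc3)C(C)(C)C)[C@@H]2C/C=C(/C)CC/C=C(/C)CC[C@@H]1[C@@]4(CO)O[C@H]4C2
F7 | step 13 | (E)-monoacetate of 20 (acetoxymethyl trans to C-1) | C=C/C(CO[Si](C)(C)C(C)(C)C)=C/CC/C(C)=C\CC/C(C)=C\C/C=C(CO)/COC(C)=O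
F8 | step 13 | acetate silyl ether (CH2OTBDPS cis to C-1) | C=C/C(CO[Si](C)(C)C(C)(C)C)=C/CC/C(C)=C\CC/C(C)=C\C/C=C(CO[Si](c1ccccc1)(c1ccccc1)C(C)(C)C)/COC(C)=O
F9 | step 13 | allylic alcohol silyl ether | C=C/C(CO[Si](C)(C)C(C)(C)C)=C/CC/C(C)=C\CC/C(C)=C\C/C=C(CO[Si](c1ccccc1)(c1ccccc1)C(C)(C)C)/CO
F10 | step 10 | diethyl 2-[(3Z,7Z)-4,8-dimethyldeca-3,7,9-trien-1-ylidene]propanedioate | C=C/C(C)=C\CC/C(C)=C\CC=C(C(=O)OCC)C(=O)OCC
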